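The data stem from a simulated flask on assumed constants; the scatter is artificial.

A leftover was what I reckoned first: how much J still stood in each flask when it stopped, since unreacted J is not yet E.

| setting | cedar | maple | ochre | green | grey | red |
|---|---|---|---|---|---|---|
| J | 0.25 M | 0.25 M | 0.25 M | 0.25 M | 0.25 M | 0.25 M (fed, over 24.0 min) |
| G | 5 equiv | 10 equiv | 5.00 equiv | 5.00 equiv (fed, over 24.0 min) | 5.00 equiv | 5.00 equiv |
| remark | run made earlier | run made earlier | everything together in a closed stirred flask, run for 30 min | all but G at the start; G goes in evenly over 24.0 min, the run ends at 30 min | one stirred flow tank at steady state, fed with the mixture as stated, mean residence time 30 min | all but J at the start; J goes in evenly over 24.0 min, the run ends at 30 min |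
| time |  |  | 30 min | 30 min |  | 30 min |

| run | time / min | E / % | J / % |
|---|---|---|---|
| cedar | 4.00 | 36.8 | 32.9 |
| cedar | 8.00 | 57.9 | 11.9 |
| cedar | 10.0 | 64.0 | 7.1 |
| cedar | 15.0 | 70.7 | 2.6 |
| cedar | 20.0 | 73.6 | 0.5 |
| maple | 0.250 | 1.3 | 85.8 |
| maple | 0.417 | 3.0 | 78.3 |
| maple | 0.833 | 9.6 | 60.8 |
| maple | 1.50 | 22.6 | 42.2 |
| maple | 3.00 | 44.4 | 18.6 |

(standard deviation of a reading: 0.3 percentage points)

1. order of the set-ups by the amount of E at the outlet or at the end, in percent of the J put in, highest first (ochre / green / grey / red)
2. amount of E at the outlet or at the end, in percent of the J put in, ochre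
3. amount of E at the outlet or at the end, in percent of the J put in, green
4. amount of E at the outlet or at the end, in percent of the J put in, grey
5. amount of E at the outlet or at the end, in percent of the J put in, red

- the stated concentrations are those of everything mixed, before any reaction; amounts are the same in each set-up
- the feed brings no volume worth counting
- the earlier runs were made in a closed, stirred flask

Cedar at 20.0 min held 0.5% of its J and showed 73.6% of E, so I took a yield s of 74.0% on reacted J.

The first rung was E's lag. In maple, s on the J lost by 1.50 min gives 42.8%, and E read 44.4% at 3.00 min, so something unseen held reacted J for about 1.50 min.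

Next came J itself. Maple fell at 0.556 /min and cedar, from 4.00 min to 10.0 min, at 0.256 /min, about half of that, so I took J's loss as first order in G, one G per J. With G near 9.50 equiv in maple, the constant k is 0.234 /M/min.

My carried quantity is τ, the pseudo-first-order life of J in the G remaining after J has taken its share: 4.27 min. It is longer than the lag.

Next came the tail after dosing, 6.00 min, then the dosing, then the run, which spans 7.02 lives, so I reckoned that ochre kept about 0.0892% of its J.

Since τ is shorter than the dosing time, I set red's J at the end of its feed at τ over the dosing time, and the tail cut that to 4.37% in my reckoning. For green I let the G beyond one equiv climb evenly from nothing at 4.80 min; taking its mean gave 3.65 lives and 2.59% of J left. For grey I reckoned 12.5% of J left. With s, I expected ochre 73.9%, green 72.1%, red 70.8%, grey 64.8%.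

The forecast gave ochre 74.5%, red 70%, green 65% and grey 61%, in the order ochre > red > green > grey, holding that “low early G lowers selectivity”, whereas I put green above red.

The flasks gave ochre > green > red > grey: 75.6%, 73.0%, 69.6%, 62.9%.

    G → Z (k = 3.00 × 10⁻⁶ /s)
    J + G → X + D (k = 0.00400 /M/s)
    X ⇌ E (K = 9.90, k = 0.0130 /s)
    X ⇌ L (K = 2.10, k = 0.00650 /s)

In ochre, J's half-life by its forward step, with G as charged, 2.3 min, was longer than X's forward half-lives, with the way back not counted, 0.89 min to E and 1.8 min to L. Green, with 2.59% of J reckoned left against red's 4.37%, ended higher at 73.0% against 69.6%, and grey, reckoned with τ of 4.27 min at 12.5% of J left, ended at 62.9%.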